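**Retrosynthetic overview**
1. Feature: ring A (ester carbon on C1, OH on C2, OMe on C4, n-pentyl on C6) is a cyclised 3,5,7-trioxododecanoyl chain; chain C2–C7 are the six ring carbons and chain C1 is the depside carbonyl.
2. Endgame: carboxylic acid ⇐ benzyl ester (hydrogenolysis); A-ring C4–OMe ⇐ C4–OH (selective O-methylation).
3. Key disconnection: the A-ring C1–C6 bond (chain C2 onto the C7 ketone, aldol then aromatisation) inside aryl 3,5,7-trioxododecanoate 12, so the depside C(=O)–O bond exists before ring A does and no 2,6-disubstituted benzoic acid has to be esterified.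
4. 12 ⇐ acylketene from diketo-dioxinone 5 + ring-B phenol 10; 5 ⇐ dioxinone 1 by two Claisen-type acylations (acetyl, then hexanoyl); 10 ⇐ olivetolic acid 6 (benzyl ester, 4-O-allyl, 2-O-methyl, deallylation).
5. Ring order: ring B is bought intact in 6; ring A is the only ring built (step 9).

Key step: step 9

Remark: the target has no stereocentre and is achiral, so no stereocontrol is required; compounds 1, 3 and 6 and the reagents named are assumed to be purchasable.

**Route**

Step 1
Reactants: 1 2,2,6-trimethyl-4H-1,3-dioxin-4-one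
Product: 2 2,2-dimethyl-6-(2-oxopropyl)-4H-1,3-dioxin-4-one
Conditions: 1 (2 equiv), LiHMDS (2 equiv), THF, −78 °C; AcCl (1 equiv), −78 → −20 °C; aq. NH4Cl
Reagents that add atoms: acetyl chloride, CC(Cl)=O
Why: γ-Deprotonation of the 6-methyl group gives the lithium dienolate, which is C-acylated at its exocyclic carbon by the acid chloride (Claisen-type acylation), while the second equivalent of dienolate takes the more acidic proton of the β-keto product and so prevents double acylation.

Step 2
Reactants: 3 hexanoyl chloride
Product: 4 N-methoxy-N-methylhexanamide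
Conditions: MeNH(OMe)·HCl, K2CO3, CH2Cl2/H2O, 0 °C → rt
Reagents that add atoms: N,O-dimethylhydroxylamine hydrochloride, CNOC.Cl
Why: Schotten–Baumann N-acylation of the liberated hydroxylamine by the acid chloride is fast and gives the N-methoxy-N-methylamide that allows a clean mono-acylation in step 3.

Step 3
Reactants: 2 2,2-dimethyl-6-(2-oxopropyl)-4H-1,3-dioxin-4-one; 4 N-methoxy-N-methylhexanamide
Product: 5 6-(2,4-dioxononyl)-2,2-dimethyl-4H-1,3-dioxin-4-one
Conditions: LDA (2.2 equiv), THF, −78 °C; then 4, −78 → −20 °C; cold aq. HCl (pH 3)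
Reagents that add atoms: none
Why: Two equivalents of LDA give the dianion of 2 (first at the ring-CH2-CO methylene, then at the terminal methyl), which reacts at its terminal carbon with the amide (dianion Claisen condensation, Weinreb ketone synthesis), the chelated tetrahedral adduct releasing the 1,3-diketone only on the acid quench.

Step 4
Reactants: 6 olivetolic acid (2,4-dihydroxy-6-pentylbenzoic acid)
Product: 7 benzyl 2,4-dihydroxy-6-pentylbenzoate
Conditions: BnBr (1.05 equiv), KHCO3, DMF, rt
Reagents that add atoms: benzyl bromide, BrCc1ccccc1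
Why: SN2 O-alkylation of the carboxylate is selective because bicarbonate deprotonates only the carboxylic acid and not the phenols, and room temperature avoids decarboxylation of the β-resorcylic acid.

Step 5
Reactants: 7 benzyl 2,4-dihydroxy-6-pentylbenzoate
Product: 8 benzyl 4-(allyloxy)-2-hydroxy-6-pentylbenzoate
Conditions: allyl bromide (1.05 equiv), K2CO3, acetone, rt
Reagents that add atoms: allyl bromide, C=CCBr
Why: Williamson etherification takes place at the 4-hydroxyl, which is the more acidic and is free, whereas the 2-hydroxyl is hydrogen-bonded to the ester carbonyl.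

Step 6
Reactants: 8 benzyl 4-(allyloxy)-2-hydroxy-6-pentylbenzoate
Product: 9 benzyl 4-(allyloxy)-2-methoxy-6-pentylbenzoate
Conditions: MeI (3 equiv), K2CO3, DMF, 40 °C
Reagents that add atoms: iodomethane, CI
Why: Williamson methylation of the remaining chelated phenol proceeds under these more forcing conditions (polar aprotic solvent, excess MeI), and the hindered benzyl ester and the allyl ether are inert to carbonate.

Step 7
Reactants: 9 benzyl 4-(allyloxy)-2-methoxy-6-pentylbenzoate
Product: 10 benzyl 4-hydroxy-2-methoxy-6-pentylbenzoate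
Conditions: Pd(PPh3)4 (5 mol %), morpholine, THF, rt
Reagents that add atoms: none
Why: Pd(0) ionises the aryl allyl ether to a π-allyl complex and the phenoxide and morpholine captures the allyl group (Tsuji–Trost deallylation), which leaves the benzyl ester and the methyl ether untouched.

Step 8
Reactants: 5 6-(2,4-dioxononyl)-2,2-dimethyl-4H-1,3-dioxin-4-one; 10 benzyl 4-hydroxy-2-methoxy-6-pentylbenzoate
Product: 12 benzyl 2-methoxy-6-pentyl-4-[(3,5,7-trioxododecanoyl)oxy]benzoate, via acylketene 11 (not isolated)
Conditions: PhMe, 110 °C, slow addition of 5 (1.5 equiv) to 10; concentrate, use crude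
Reagents that add atoms: none
Why: Thermal retro-[4+2] fragmentation of the dioxinone (retro-hetero-Diels–Alder) expels acetone and gives acylketene 11, which the phenol captures at the ketene carbon to give the aryl β-keto ester, the slow addition keeping the phenol in excess so that intermolecular capture should outrun closure of the ketene onto its own C5 enol oxygen.

Step 9
Reactants: 12 benzyl 2-methoxy-6-pentyl-4-[(3,5,7-trioxododecanoyl)oxy]benzoate
Product: 14 benzyl 4-[(2,4-dihydroxy-6-pentylbenzoyl)oxy]-2-methoxy-6-pentylbenzoate, via cyclic aldol adduct 13 (not isolated)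
Conditions: Et3N (2 equiv), CH2Cl2, 0 °C → rt; then HCl (4 M in dioxane), rt
Reagents that add atoms: none
Why: Et3N reversibly enolises the C2 methylene of 12, which is activated by both the aryl ester carbonyl and the C3 ketone, and this enolate adds to the C7 ketone in an intramolecular aldol reaction that forms the chain C2–C7 bond (the C1–C6 bond of ring A) and gives the cyclic β-diketone 13. HCl then eliminates the tertiary C7 hydroxyl and the C3 and C5 carbonyls enolise, so that the benzene ring forms irreversibly; the two transient stereocentres of 13 vanish and none has to be controlled. The closest known reaction type is the biomimetic aldol cyclisation and aromatisation of 3,5,7-trioxoalkanoates to β-resorcylates under mild base then acid, the orsellinate-type folding of a tetraketide. The carbocycle closes in the 6-exo-trig mode (enolendo with respect to the C2=C3 enolate). The step needs this carbon–carbon closure to beat two closures that expel the aryloxide: attack of the C5 enol oxygen on the ester carbonyl (4-hydroxy-2-pyranone) and attack of C6 on the ester carbonyl (Claisen mode, acylphloroglucinol). A ketone is the better electrophile for the carbon nucleophile, the weak amine base in aprotic CH2Cl2 at or below room temperature forms only mono-enolates and brings no transesterifying nucleophile, and the acid quench follows as soon as 12 is consumed.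

Step 10
Reactants: 14 benzyl 4-[(2,4-dihydroxy-6-pentylbenzoyl)oxy]-2-methoxy-6-pentylbenzoate
Product: 15 benzyl 4-[(2-hydroxy-4-methoxy-6-pentylbenzoyl)oxy]-2-methoxy-6-pentylbenzoate
Conditions: MeI (1.1 equiv), K2CO3 (1.1 equiv), acetone, rt
Reagents that add atoms: iodomethane, CI
Why: Williamson methylation should be selective for the A-ring 4-hydroxyl (para to the ester carbonyl, more acidic, free), since the 2-hydroxyl is chelated to the depside carbonyl, and the hindered 2,6-disubstituted aryl ester is stable to carbonate in acetone.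

Step 11
Reactants: 15 benzyl 4-[(2-hydroxy-4-methoxy-6-pentylbenzoyl)oxy]-2-methoxy-6-pentylbenzoate
Product: 16 2'-O-methylperlatolic acid (4-[(2-hydroxy-4-methoxy-6-pentylbenzoyl)oxy]-2-methoxy-6-pentylbenzoic acid)
Conditions: H2 (1 atm), 10 % Pd/C, EtOAc, rt
Reagents that add atoms: none
Why: Hydrogenolysis of the benzylic C–O bond frees the carboxylic acid under neutral conditions that cannot hydrolyse or transesterify the depside ester, and nothing else in 15 is reducible.

**Compound list**
1 | 2,2,6-trimethyl-4H-1,3-dioxin-4-one | CC1=CC(=O)OC(C)(C)O1 | starting material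
2 | 2,2-dimethyl-6-(2-oxopropyl)-4H-1,3-dioxin-4-one | CC(=O)CC1=CC(=O)OC(C)(C)O1 | intermediate
3 | hexanoyl chloride | CCCCCC(Cl)=O | starting material
4 | N-methoxy-N-methylhexanamide | CCCCCC(=O)N(C)OC | intermediate
5 | 6-(2,4-dioxononyl)-2,2-dimethyl-4H-1,3-dioxin-4-one | CCCCCC(=O)CC(=O)CC1=CC(=O)OC(C)(C)O1 | intermediate
6 | olivetolic acid (2,4-dihydroxy-6-pentylbenzoic acid) | CCCCCc1cc(O)cc(O)c1C(=O)O | starting material
7 | benzyl 2,4-dihydroxy-6-pentylbenzoate | CCCCCc1cc(O)cc(O)c1C(=O)OCc1ccccc1 | intermediate
8 | benzyl 4-(allyloxy)-2-hydroxy-6-pentylbenzoate | CCCCCc1cc(OCC=C)cc(O)c1C(=O)OCc1ccccc1 | intermediate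
9 | benzyl 4-(allyloxy)-2-methoxy-6-pentylbenzoate | CCCCCc1cc(OCC=C)cc(OC)c1C(=O)OCc1ccccc1 | intermediate
10 | benzyl 4-hydroxy-2-methoxy-6-pentylbenzoate | CCCCCc1cc(O)cc(OC)c1C(=O)OCc1ccccc1 | intermediate
11 | acylketene 3,5,7-trioxododec-1-en-1-one (transient, step 8) | CCCCCC(=O)CC(=O)CC(=O)C=C=O | intermediate
12 | benzyl 2-methoxy-6-pentyl-4-[(3,5,7-trioxododecanoyl)oxy]benzoate | CCCCCC(=O)CC(=O)CC(=O)CC(=O)Oc1cc(CCCCC)c(C(=O)OCc2ccccc2)c(OC)c1 | intermediate
13 | benzyl 4-{[(2-hydroxy-4,6-dioxo-2-pentylcyclohexyl)carbonyl]oxy}-2-methoxy-6-pentylbenzoate (cyclic aldol adduct, diastereomer mixture, transient, step 9) | CCCCCC1(O)CC(=O)CC(=O)C1C(=O)Oc1cc(CCCCC)c(C(=O)OCc2ccccc2)c(OC)c1 | intermediate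
14 | benzyl 4-[(2,4-dihydroxy-6-pentylbenzoyl)oxy]-2-methoxy-6-pentylbenzoate | CCCCCc1cc(O)cc(O)c1C(=O)Oc1cc(CCCCC)c(C(=O)OCc2ccccc2)c(OC)c1 | intermediate
15 | benzyl 4-[(2-hydroxy-4-methoxy-6-pentylbenzoyl)oxy]-2-methoxy-6-pentylbenzoate | CCCCCc1cc(OC)cc(O)c1C(=O)Oc1cc(CCCCC)c(C(=O)OCc2ccccc2)c(OC)c1 | intermediate
16 | 2'-O-methylperlatolic acid | CCCCCc1cc(OC)cc(O)c1C(=O)Oc1cc(CCCCC)c(C(=O)O)c(OC)c1 | target

**Step count**
Total: 11 steps. Longest linear sequence: 8 steps (steps 4–11, from olivetolic acid 6 to 16).

**Steps most likely to fail**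

Step 9 (key step). Closure through the C5 enol oxygen onto the ester carbonyl, or through C6 onto the ester carbonyl, may outrun the C2→C7 aldol; either path expels the aryloxide and the depside linkage is lost. The fallback keeps the same aldol aromatisation but runs it before the acyl transfer. It sets out from 5: with Et3N in CH2Cl2 at rt the dioxinone C5 carbon should add to the side-chain C4' ketone and aromatise with the acetonide retained, giving 7-hydroxy-2,2-dimethyl-5-pentyl-4H-1,3-benzodioxin-4-one F1. Methylation with MeI and K2CO3 in acetone would give 7-methoxy-2,2-dimethyl-5-pentyl-4H-1,3-benzodioxin-4-one F2. Irradiation of F2 at 300 nm in CH2Cl2 in the presence of phenol 10 should expel acetone and form the quinone ketene 3-methoxy-6-(oxomethylidene)-5-pentylcyclohexa-2,4-dien-1-one F3, which 10 captures to give the salicylate-type aryl ester (photochemical acylation). The fallback comes back to the route at 15.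

Step 8. The acylketene may close onto its own C5 enol oxygen (pyranone formation) faster than the weakly nucleophilic phenol captures it, and on prolonged heating the aryl ester may shed the aryloxide in the same way. The fallback forms the depside ester by mixed-anhydride esterification of a finished ring A. It sets out from 7 and 10: selective 4-O-methylation of 7 (MeI, K2CO3, acetone, rt) would give benzyl 2-hydroxy-4-methoxy-6-pentylbenzoate F4, and hydrogenolysis (H2, Pd/C, EtOAc) would give 2-hydroxy-4-methoxy-6-pentylbenzoic acid F5. Trifluoroacetic anhydride in toluene at rt should convert F5 into the mixed anhydride 2-hydroxy-4-methoxy-6-pentylbenzoic trifluoroacetic anhydride F6, which acylates phenol 10. The fallback comes back to the route at 15.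

Step 3. Proton transfer from the enolisable amide to the dianion, incomplete second deprotonation, or premature cyclisation of the polyanionic adduct may lower conversion to 5. The fallback replaces the dianion by soft enolisation, C-acylation and decarboxylation. It sets out from 1 and 3: the lithium dienolate of 1 (LiHMDS, THF, −78 °C) is acylated with allyl malonyl chloride to give allyl 4-(2,2-dimethyl-4-oxo-4H-1,3-dioxin-6-yl)-3-oxobutanoate F7. Its magnesium enolate (MgCl2, pyridine, CH2Cl2, 0 °C) is C-acylated with hexanoyl chloride 3 to give allyl 2-[(2,2-dimethyl-4-oxo-4H-1,3-dioxin-6-yl)acetyl]-3-oxooctanoate F8. Pd(PPh3)4 and morpholine in THF remove the allyl group, and the resulting 2-[(2,2-dimethyl-4-oxo-4H-1,3-dioxin-6-yl)acetyl]-3-oxooctanoic acid F9 decarboxylates in the flask. The fallback comes back to the route at 5.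

**Further compounds**
F1 | step 9 | 7-hydroxy-2,2-dimethyl-5-pentyl-4H-1,3-benzodioxin-4-one | CCCCCc1cc(O)cc2OC(C)(C)OC(=O)c12
F2 | step 9 | 7-methoxy-2,2-dimethyl-5-pentyl-4H-1,3-benzodioxin-4-one | CCCCCc1cc(OC)cc2OC(C)(C)OC(=O)c12
F3 | step 9 | 3-methoxy-6-(oxomethylidene)-5-pentylcyclohexa-2,4-dien-1-one | CCCCCC1=CC(OC)=CC(=O)C1=C=O
F4 | step 8 | benzyl 2-hydroxy-4-methoxy-6-pentylbenzoate | CCCCCc1cc(OC)cc(O)c1C(=O)OCc1ccccc1
F5 | step 8 | 2-hydroxy-4-methoxy-6-pentylbenzoic acid | CCCCCc1cc(OC)cc(O)c1C(=O)O
F6 | step 8 | 2-hydroxy-4-methoxy-6-pentylbenzoic trifluoroacetic anhydride | CCCCCc1cc(OC)cc(O)c1C(=O)OC(=O)C(F)(F)F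
F7 | step 3 | allyl 4-(2,2-dimethyl-4-oxo-4H-1,3-dioxin-6-yl)-3-oxobutanoate | C=CCOC(=O)CC(=O)CC1=CC(=O)OC(C)(C)O1
F8 | step 3 | allyl 2-[(2,2-dimethyl-4-oxo-4H-1,3-dioxin-6-yl)acetyl]-3-oxooctanoate | CCCCCC(=O)C(C(=O)OCC=C)C(=O)CC1=CC(=O)OC(C)(C)O1
F9 | step 3 | 2-[(2,2-dimethyl-4-oxo-4H-1,3-dioxin-6-yl)acetyl]-3-oxooctanoic acid | CCCCCC(=O)C(C(=O)O)C(=O)CC1=CC(=O)OC(C)(C)O1
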